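Numbering: N1, C2 (N-bearing) and C7 (ester-bearing) belong to the indoline. Ring C is C2–C16–C17–C20–C19–C18, the azocane adds C6–C5–N4 between C7 and C20, and the pyrrolidine is N4–C3–C14–C15(OH)–C20.
Enabling feature: on ring C the carbamate nitrogen N1 at C2 and the ester carbon on the adjacent C16 stand trans, and N1 reaches C2 through the arene and C7. Both bonds can therefore come from one anti addition of N1 and CO across a C2=C16 cyclohexene, with 5-exo closure of the indoline.
Cuts, in retrosynthetic order: N4–C5 (azocane); N1–C2 together with C16–CO2Me (key step); the acyl–N1 bond of an oxindole that masks the C7 ester and N1; C2–C7; N4–C3 and C15–C14.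
Forward: ring C comes with 1 and the pyrrolidine is closed onto it. The spiro ketone becomes a regiodefined enol triflate, which is joined to an oxindole at C7. The lactam is opened to aryl carbamate plus methyl ester, then the indoline and finally the azocane close.
Stereochemistry: C15 comes from a Noyori hydrogenation, C20 from a chiral lithium amide that picks one arm of the ketone, and C7 from a chiral palladium catalyst. C2 and C16 come from the key step (face from the ring C half-chair, trans relation from the mechanism).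
Design points: C7 becomes quaternary in the coupling itself, so the double bond cannot migrate, and no free 2-aminophenylacetate (which would lactamise) ever exists. The C5 oxygen goes from silyl ether directly to bromide, so no γ-hydroxy ester can lactonise.

Key step: step 14

Assumption: acid 1 is taken as a catalogue compound. The chiral base (step 7) is used as the enantiomer that furnishes 12, the sense being checked in a model run. The sense of induction of the chiral ligand (step 9) is assigned by analogy, and the mirror-image reagent is used if a model run shows the opposite sense.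

Step 1
Reactants: 1 8-[(tert-butoxycarbonyl)amino]-1,4-dioxaspiro[4.5]decane-8-carboxylic acid; 2 potassium ethyl malonate
Product: 4 ethyl 3-{8-[(tert-butoxycarbonyl)amino]-1,4-dioxaspiro[4.5]decan-8-yl}-3-oxopropanoate, via acyl imidazolide 3 (not isolated)
Conditions: 1,1'-carbonyldiimidazole, THF, rt; then 2, MgCl2, Et3N, MeCN, rt to 40 °C
Reagents that add atoms: 1,1'-carbonyldiimidazole, O=C(n1ccnc1)n1ccnc1 (imidazolyl group of 3 only)
Why: Masamune–Brooks-type C-acylation of the magnesium malonate half-ester enolate by the acyl imidazolide, followed by loss of CO2, adds C14 and C3 under near-neutral conditions that spare Boc and ketal, and no stereocentre is formed.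

Step 2
Reactants: 4 ethyl 3-{8-[(tert-butoxycarbonyl)amino]-1,4-dioxaspiro[4.5]decan-8-yl}-3-oxopropanoate
Product: 5 ethyl (3S)-3-{8-[(tert-butoxycarbonyl)amino]-1,4-dioxaspiro[4.5]decan-8-yl}-3-hydroxypropanoate
Conditions: RuCl2[(R)-BINAP] (1 mol %), H2 (50 bar), EtOH, 50 °C
Reagents that add atoms: none
Why: Noyori asymmetric hydrogenation of a β-keto ester, in which the ester-chelated ruthenium hydride of the (R)-BINAP complex should deliver hydrogen to one ketone face and set C15 as (S), the descriptor following from the quaternary C20 outranking CH2CO2Et.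

Step 3
Reactants: 5 ethyl (3S)-3-{8-[(tert-butoxycarbonyl)amino]-1,4-dioxaspiro[4.5]decan-8-yl}-3-hydroxypropanoate
Product: 6 ethyl (3S)-3-{8-[(tert-butoxycarbonyl)amino]-1,4-dioxaspiro[4.5]decan-8-yl}-3-[(tert-butyldimethylsilyl)oxy]propanoate
Conditions: TBSOTf (1.2 equiv), 2,6-lutidine, CH2Cl2, −40 to 0 °C
Reagents that add atoms: tert-butyldimethylsilyl triflate, CC(C)(C)[Si](C)(C)OS(=O)(=O)C(F)(F)F
Why: O-silylation with the silyl triflate is fast enough for a secondary alcohol next to a quaternary carbon, and at low temperature with little excess reagent the carbamate and the ketal should stay intact.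

Step 4
Reactants: 6 ethyl (3S)-3-{8-[(tert-butoxycarbonyl)amino]-1,4-dioxaspiro[4.5]decan-8-yl}-3-[(tert-butyldimethylsilyl)oxy]propanoate
Product: 7 tert-butyl N-{8-[(1S)-1-[(tert-butyldimethylsilyl)oxy]-3-hydroxypropyl]-1,4-dioxaspiro[4.5]decan-8-yl}carbamate
Conditions: LiBH4, THF, 0 °C to rt
Reagents that add atoms: none
Why: Chemoselective borohydride reduction of the ester brings C3 to the alcohol level without touching carbamate, ketal or silyl ether.

Step 5
Reactants: 7 tert-butyl N-{8-[(1S)-1-[(tert-butyldimethylsilyl)oxy]-3-hydroxypropyl]-1,4-dioxaspiro[4.5]decan-8-yl}carbamate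
Product: 9 tert-butyl (12S)-12-[(tert-butyldimethylsilyl)oxy]-1,4-dioxa-9-azadispiro[4.2.4.2]tetradecane-9-carboxylate, via primary mesylate 8 (not isolated)
Conditions: MsCl, Et3N, CH2Cl2, 0 °C; solvent switch; KOt-Bu, THF, 0 °C to rt
Reagents that add atoms: methanesulfonyl chloride, CS(=O)(=O)Cl (mesyl group of 8 only)
Why: Intramolecular SN2 N-alkylation (5-exo-tet) of the carbamate anion on the primary mesylate forms N4–C3 and closes the pyrrolidine, helped by the geminal substitution at C20 and leaving C15 untouched.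

Step 6
Reactants: 9 tert-butyl (12S)-12-[(tert-butyldimethylsilyl)oxy]-1,4-dioxa-9-azadispiro[4.2.4.2]tetradecane-9-carboxylate
Product: 10 tert-butyl (4S)-4-[(tert-butyldimethylsilyl)oxy]-8-oxo-1-azaspiro[4.5]decane-1-carboxylate
Conditions: PPTS (0.2 equiv), acetone–H2O 9:1, 55 °C
Reagents that add atoms: water, O
Why: Mild acid-catalysed ketal hydrolysis frees the C2 ketone, while Boc and the hindered secondary silyl ether tolerate pyridinium tosylate.

Step 7
Reactants: 10 tert-butyl (4S)-4-[(tert-butyldimethylsilyl)oxy]-8-oxo-1-azaspiro[4.5]decane-1-carboxylate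
Product: 12 tert-butyl (4S,5R)-4-[(tert-butyldimethylsilyl)oxy]-8-[(trifluoromethylsulfonyl)oxy]-1-azaspiro[4.5]dec-7-ene-1-carboxylate, via lithium enolate 11 (not isolated)
Conditions: twofold-symmetric bis(1-phenylethyl)amine (enantiomer matched to the required C20 configuration), n-BuLi, LiCl, THF, −78 °C; 10, −100 to −78 °C; then N-(5-chloropyridin-2-yl)triflimide, −78 to −20 °C
Reagents that add atoms: N-(5-chloropyridin-2-yl)bis(trifluoromethanesulfonimide), O=S(=O)(N(c1ccc(Cl)cn1)S(=O)(=O)C(F)(F)F)C(F)(F)F; lithium bis(1-phenylethyl)amide, [Li+].CC([N-]C(C)c1ccccc1)c1ccccc1 (lithium of 11 only; the SMILES omits the hand of this base)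
Why: Desymmetrising deprotonation of a 4,4-disubstituted cyclohexanone by a twofold-symmetric chiral lithium amide followed by enolate O-triflation should remove the axial proton of the C16 arm in the chair with C15 equatorial and N4 axial, which places the alkene at C2=C16, makes C20 a stereocentre (R), and leaves the minor isomer as a separable diastereomer.

Step 8
Reactants: 13 1-benzylindolin-2-one; 14 (2-bromoethoxy)(tert-butyl)dimethylsilane
Product: 16 rac-1-benzyl-3-{2-[(tert-butyldimethylsilyl)oxy]ethyl}indolin-2-one, via lithium enolate 15 (not isolated)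
Conditions: 13 (1.3 equiv), LiN(SiMe3)2, THF, −78 °C; then 14, DMPU, −78 °C to rt
Reagents that add atoms: lithium hexamethyldisilazide, [Li+].C[Si](C)(C)[N-][Si](C)(C)C (lithium of 15 only)
Why: SN2 alkylation of the oxindole enolate at C7 installs C6–C5–O, a slight excess of 13 holds back a second alkylation, and the racemic C7–H centre is harmless because step 9 erases it.

Step 9
Reactants: 12 tert-butyl (4S,5R)-4-[(tert-butyldimethylsilyl)oxy]-8-[(trifluoromethylsulfonyl)oxy]-1-azaspiro[4.5]dec-7-ene-1-carboxylate; 16 rac-1-benzyl-3-{2-[(tert-butyldimethylsilyl)oxy]ethyl}indolin-2-one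
Product: 18 tert-butyl (4S,5R)-8-[(3R)-1-benzyl-3-{2-[(tert-butyldimethylsilyl)oxy]ethyl}-2-oxoindolin-3-yl]-4-[(tert-butyldimethylsilyl)oxy]-1-azaspiro[4.5]dec-7-ene-1-carboxylate, via sodium enolate 17 (not isolated)
Conditions: 16 (1.3 equiv), NaOt-Bu (1.25 equiv), toluene, rt; then 12, PdMe2(tmeda) (5 mol %), L* (6 mol %), 40 °C; L* = axially chiral P-stereogenic 2-[tert-butyl(phenyl)phosphino]-2'-(dimethylamino)-1,1'-binaphthyl
Reagents that add atoms: sodium tert-butoxide, [Na+].CC(C)(C)[O-] (sodium of 17 only)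
Why: Palladium-catalysed enantioselective α-alkenylation of a 3-alkyloxindole enolate (oxidative addition of zerovalent palladium to the enol triflate, enolate binding, C–C reductive elimination) forms C2–C7, the planar enolate erasing the configuration of 16 and the ligand choosing the face so that C7 is set as (R) (the spatial arrangement that reads 7S in the target), and because C7 becomes quaternary in this very event the C2=C16 bond cannot slip into conjugation.

Step 10
Reactants: 18 tert-butyl (4S,5R)-8-[(3R)-1-benzyl-3-{2-[(tert-butyldimethylsilyl)oxy]ethyl}-2-oxoindolin-3-yl]-4-[(tert-butyldimethylsilyl)oxy]-1-azaspiro[4.5]dec-7-ene-1-carboxylate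
Product: 19 tert-butyl (4S,5R)-4-[(tert-butyldimethylsilyl)oxy]-8-[(3R)-3-{2-[(tert-butyldimethylsilyl)oxy]ethyl}-2-oxoindolin-3-yl]-1-azaspiro[4.5]dec-7-ene-1-carboxylate
Conditions: Na, NH3(l)–THF, −78 °C; NH4Cl
Reagents that add atoms: none
Why: Birch-type dissolving-metal cleavage of the benzylic C–N bond of the lactam frees N1–H, while the isolated trisubstituted alkene, Boc and the silyl ethers are inert at −78 °C and no stereocentre is touched.

Step 11
Reactants: 19 tert-butyl (4S,5R)-4-[(tert-butyldimethylsilyl)oxy]-8-[(3R)-3-{2-[(tert-butyldimethylsilyl)oxy]ethyl}-2-oxoindolin-3-yl]-1-azaspiro[4.5]dec-7-ene-1-carboxylate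
Product: 20 methyl (3R)-3-[(4S,5R)-1-(tert-butoxycarbonyl)-4-[(tert-butyldimethylsilyl)oxy]-1-azaspiro[4.5]dec-7-en-8-yl]-3-{2-[(tert-butyldimethylsilyl)oxy]ethyl}-2-oxoindoline-1-carboxylate
Conditions: ClCO2Me, Et3N, DMAP (0.2 equiv), CH2Cl2, 0 °C to rt
Reagents that add atoms: methyl chloroformate, COC(=O)Cl
Why: DMAP-catalysed N-acylation installs the N1 carbamate of the target and turns the lactam into an imide whose ring carbonyl is activated for opening, C- and O-acylation being impossible at the quaternary C7.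

Step 12
Reactants: 20 methyl (3R)-3-[(4S,5R)-1-(tert-butoxycarbonyl)-4-[(tert-butyldimethylsilyl)oxy]-1-azaspiro[4.5]dec-7-en-8-yl]-3-{2-[(tert-butyldimethylsilyl)oxy]ethyl}-2-oxoindoline-1-carboxylate
Product: 22 (2R)-2-[(4S,5R)-1-(tert-butoxycarbonyl)-4-[(tert-butyldimethylsilyl)oxy]-1-azaspiro[4.5]dec-7-en-8-yl]-4-[(tert-butyldimethylsilyl)oxy]-2-{2-[(methoxycarbonyl)amino]phenyl}butanoic acid, via lithium peroxycarboxylate 21 (not isolated)
Conditions: LiOH, H2O2, THF–H2O, 0 °C; Na2SO3; then HCl to pH 4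
Reagents that add atoms: hydrogen peroxide, OO; lithium hydroxide, [Li+].[OH-] (lithium of 21 only)
Why: Hydroperoxide cleavage of an N-acyl carbamate, as used for N-acyl oxazolidinones and N-Boc lactams, sends the small α-effect nucleophile to the more electrophilic ring acyl carbonyl, expels the aryl carbamate anion and after sulfite reduction gives the acid, the quaternary C7 being unable to epimerise.

Step 13
Reactants: 22 (2R)-2-[(4S,5R)-1-(tert-butoxycarbonyl)-4-[(tert-butyldimethylsilyl)oxy]-1-azaspiro[4.5]dec-7-en-8-yl]-4-[(tert-butyldimethylsilyl)oxy]-2-{2-[(methoxycarbonyl)amino]phenyl}butanoic acid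
Product: 23 methyl (2R)-2-[(4S,5R)-1-(tert-butoxycarbonyl)-4-[(tert-butyldimethylsilyl)oxy]-1-azaspiro[4.5]dec-7-en-8-yl]-4-[(tert-butyldimethylsilyl)oxy]-2-{2-[(methoxycarbonyl)amino]phenyl}butanoate
Conditions: Me3SiCHN2, toluene–MeOH, 0 °C
Reagents that add atoms: (trimethylsilyl)diazomethane, C[Si](C)(C)C=[N+]=[N-]
Why: Esterification by O-alkylation of the carboxylic acid with a diazomethane equivalent needs no attack at the crowded C7 carbonyl and no base that could re-close the oxindole.

Step 14
Reactants: 23 methyl (2R)-2-[(4S,5R)-1-(tert-butoxycarbonyl)-4-[(tert-butyldimethylsilyl)oxy]-1-azaspiro[4.5]dec-7-en-8-yl]-4-[(tert-butyldimethylsilyl)oxy]-2-{2-[(methoxycarbonyl)amino]phenyl}butanoate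
Product: 24 (2R,7S,15S,16R,20R)-dispiro[indoline-2,1'-cyclohexane-4',2''-pyrrolidine] with N1-CO2Me; CO2Me plus CH2CH2OTBS on C7; CO2Me on C16 trans to N1; N4-Boc; C15-OTBS
Conditions: PdCl2(MeCN)2 (15 mol %), 1,4-benzoquinone (2 equiv), LiCl (1 equiv), NaOAc (0.3 equiv), CO (1 atm), MeOH–THF 1:1, 35 °C
Reagents that add atoms: carbon monoxide, [C-]#[O+]; methanol, CO
Why: Proposed new method: chloride-ligated divalent palladium binds the C2=C16 alkene, the aryl carbamate N1–H attacks the more substituted C2 on the face away from the metal (anti-aminopalladation, 5-exo-trig closure of the indoline ring), CO inserts into the secondary C16–Pd bond with retention, methanol cleaves the acyl complex and benzoquinone returns zerovalent palladium to the divalent state. The closest known reaction type is the intramolecular amino-alkoxycarbonylation (aza-Wacker cyclisation with CO capture) of terminal and 1,2-disubstituted alkenes by carbamates, ureas and sulfonamides; new here is a trisubstituted ring alkene next to a quaternary carbon, so that a fully substituted C–N centre results. C2 is controlled by the ring C half-chair: with the branched C15 carbon equatorial and N4 axial on C20, trans-diaxial (Fürst–Plattner-type) addition with nitrogen at C2 puts palladium at C16 on the N4 face, where the Boc carbonyl can assist, and brings N1 in on the opposite face, whereas the other half-chair would set the silyloxy-bearing C15 1,3-diaxial to the metal. C16 follows from C2, since anti addition and retentive carbonylation leave the ester trans to N1, and the pre-set C7 then carries C6 on the C16 side of the new indoline, as the azocane requires. The step needs 5-exo over 6-endo attack (secured by Markovnikov polarisation towards C2 and the three-atom arene–C7 link), CO insertion faster than β-hydride elimination towards C17 (CO atmosphere, chloride, mild temperature) and N1 as the only nucleophile (N4 bears no hydrogen, the C5 oxygen is silylated, and the near-neutral quinone system spares Boc and silyl ethers). The C–N bond formation is not reversible under these conditions, and C16 receives its ester only after C2 has become quaternary.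

Step 15
Reactants: 24 (2R,7S,15S,16R,20R)-dispiro indoline with C7-CH2CH2OTBS
Product: 25 (2R,7S,15S,16R,20R)-dispiro indoline as 24 but with CH2CH2Br on C7
Conditions: Ph3PBr2 (1.2 equiv), CH2Cl2, 0 °C to rt
Reagents that add atoms: dibromotriphenylphosphorane, BrP(Br)(c1ccccc1)(c1ccccc1)c1ccccc1
Why: Appel-type substitution run directly on the silyl ether exchanges the primary O–Si for an oxyphosphonium group that bromide displaces, so the γ-hydroxy ester that would lactonise onto the C7 ester is never set free, and the neopentyl-like C15 silyl ether is too hindered to react.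

Step 16
Reactants: 25 (2R,7S,15S,16R,20R)-dispiro indoline with C7-CH2CH2Br
Product: 27 CNP0144467.1 (2R,7S,15S,16R,20R), via amino alcohol hydrochloride 26 (not isolated)
Conditions: HCl (3 M in MeOH), rt; evaporate; then i-Pr2NEt, NaI (0.2 equiv), MeCN (2 mM), 70 °C
Reagents that add atoms: hydrogen chloride, Cl (chloride of 26 only)
Why: Acidolysis removes Boc and the C15 silyl ether, and the freed secondary amine N4, held cis to the C7 side chain across ring C, then displaces the primary halide (Finkelstein-assisted intramolecular N-alkylation, 8-exo-tet) at high dilution under a base too weak to epimerise C16.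

Compound list
1 | 8-[(tert-butoxycarbonyl)amino]-1,4-dioxaspiro[4.5]decane-8-carboxylic acid | CC(C)(C)OC(=O)NC1(C(=O)O)CCC2(CC1)OCCO2 | starting material
2 | potassium ethyl malonate | CCOC(=O)CC(=O)[O-].[K+] | starting material
3 | tert-butyl N-[8-(imidazole-1-carbonyl)-1,4-dioxaspiro[4.5]decan-8-yl]carbamate | CC(C)(C)OC(=O)NC1(C(=O)n2ccnc2)CCC2(CC1)OCCO2 | intermediate
4 | ethyl 3-{8-[(tert-butoxycarbonyl)amino]-1,4-dioxaspiro[4.5]decan-8-yl}-3-oxopropanoate | CCOC(=O)CC(=O)C1(NC(=O)OC(C)(C)C)CCC2(CC1)OCCO2 | intermediate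
5 | ethyl (3S)-3-{8-[(tert-butoxycarbonyl)amino]-1,4-dioxaspiro[4.5]decan-8-yl}-3-hydroxypropanoate | CCOC(=O)C[C@H](O)C1(NC(=O)OC(C)(C)C)CCC2(CC1)OCCO2 | intermediate
6 | ethyl (3S)-3-{8-[(tert-butoxycarbonyl)amino]-1,4-dioxaspiro[4.5]decan-8-yl}-3-[(tert-butyldimethylsilyl)oxy]propanoate | CCOC(=O)C[C@H](O[Si](C)(C)C(C)(C)C)C1(NC(=O)OC(C)(C)C)CCC2(CC1)OCCO2 | intermediate
7 | tert-butyl N-{8-[(1S)-1-[(tert-butyldimethylsilyl)oxy]-3-hydroxypropyl]-1,4-dioxaspiro[4.5]decan-8-yl}carbamate | OCC[C@H](O[Si](C)(C)C(C)(C)C)C1(NC(=O)OC(C)(C)C)CCC2(CC1)OCCO2 | intermediate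
8 | (3S)-3-{8-[(tert-butoxycarbonyl)amino]-1,4-dioxaspiro[4.5]decan-8-yl}-3-[(tert-butyldimethylsilyl)oxy]propyl methanesulfonate | CS(=O)(=O)OCC[C@H](O[Si](C)(C)C(C)(C)C)C1(NC(=O)OC(C)(C)C)CCC2(CC1)OCCO2 | intermediate
9 | tert-butyl (12S)-12-[(tert-butyldimethylsilyl)oxy]-1,4-dioxa-9-azadispiro[4.2.4.2]tetradecane-9-carboxylate | CC(C)(C)OC(=O)N1CC[C@H](O[Si](C)(C)C(C)(C)C)C12CCC3(CC2)OCCO3 | intermediate
10 | tert-butyl (4S)-4-[(tert-butyldimethylsilyl)oxy]-8-oxo-1-azaspiro[4.5]decane-1-carboxylate | CC(C)(C)OC(=O)N1CC[C@H](O[Si](C)(C)C(C)(C)C)C12CCC(=O)CC2 | intermediate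
11 | lithium (4S,5R)-1-(tert-butoxycarbonyl)-4-[(tert-butyldimethylsilyl)oxy]-1-azaspiro[4.5]dec-7-en-8-olate | [Li+].[O-]C1=CC[C@@]2(CC1)N(C(=O)OC(C)(C)C)CC[C@@H]2O[Si](C)(C)C(C)(C)C | intermediate
12 | tert-butyl (4S,5R)-4-[(tert-butyldimethylsilyl)oxy]-8-[(trifluoromethylsulfonyl)oxy]-1-azaspiro[4.5]dec-7-ene-1-carboxylate | O=S(=O)(OC1=CC[C@@]2(CC1)N(C(=O)OC(C)(C)C)CC[C@@H]2O[Si](C)(C)C(C)(C)C)C(F)(F)F | intermediate
13 | 1-benzylindolin-2-one | O=C1Cc2ccccc2N1Cc1ccccc1 | starting material
14 | (2-bromoethoxy)(tert-butyl)dimethylsilane | CC(C)(C)[Si](C)(C)OCCBr | starting material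
15 | lithium 1-benzyl-1H-indol-2-olate (enolate of 13) | [Li+].[O-]C1=Cc2ccccc2N1Cc1ccccc1 | intermediate
16 | rac-1-benzyl-3-{2-[(tert-butyldimethylsilyl)oxy]ethyl}indolin-2-one | O=C1C(CCO[Si](C)(C)C(C)(C)C)c2ccccc2N1Cc1ccccc1 | intermediate
17 | sodium 1-benzyl-3-{2-[(tert-butyldimethylsilyl)oxy]ethyl}-1H-indol-2-olate (enolate of 16) | [Na+].[O-]C1=C(CCO[Si](C)(C)C(C)(C)C)c2ccccc2N1Cc1ccccc1 | intermediate
18 | tert-butyl (4S,5R)-8-[(3R)-1-benzyl-3-{2-[(tert-butyldimethylsilyl)oxy]ethyl}-2-oxoindolin-3-yl]-4-[(tert-butyldimethylsilyl)oxy]-1-azaspiro[4.5]dec-7-ene-1-carboxylate | O=C1N(Cc2ccccc2)c2ccccc2[C@@]1(CCO[Si](C)(C)C(C)(C)C)C1=CC[C@@]2(CC1)N(C(=O)OC(C)(C)C)CC[C@@H]2O[Si](C)(C)C(C)(C)C | intermediate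
19 | tert-butyl (4S,5R)-4-[(tert-butyldimethylsilyl)oxy]-8-[(3R)-3-{2-[(tert-butyldimethylsilyl)oxy]ethyl}-2-oxoindolin-3-yl]-1-azaspiro[4.5]dec-7-ene-1-carboxylate | O=C1Nc2ccccc2[C@@]1(CCO[Si](C)(C)C(C)(C)C)C1=CC[C@@]2(CC1)N(C(=O)OC(C)(C)C)CC[C@@H]2O[Si](C)(C)C(C)(C)C | intermediate
20 | methyl (3R)-3-[(4S,5R)-1-(tert-butoxycarbonyl)-4-[(tert-butyldimethylsilyl)oxy]-1-azaspiro[4.5]dec-7-en-8-yl]-3-{2-[(tert-butyldimethylsilyl)oxy]ethyl}-2-oxoindoline-1-carboxylate | O=C1N(C(=O)OC)c2ccccc2[C@@]1(CCO[Si](C)(C)C(C)(C)C)C1=CC[C@@]2(CC1)N(C(=O)OC(C)(C)C)CC[C@@H]2O[Si](C)(C)C(C)(C)C | intermediate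
21 | lithium salt of the peroxy acid corresponding to 22 | [Li+].[O-]OC(=O)[C@@](CCO[Si](C)(C)C(C)(C)C)(c1ccccc1NC(=O)OC)C1=CC[C@@]2(CC1)N(C(=O)OC(C)(C)C)CC[C@@H]2O[Si](C)(C)C(C)(C)C | intermediate
22 | (2R)-2-[(4S,5R)-1-(tert-butoxycarbonyl)-4-[(tert-butyldimethylsilyl)oxy]-1-azaspiro[4.5]dec-7-en-8-yl]-4-[(tert-butyldimethylsilyl)oxy]-2-{2-[(methoxycarbonyl)amino]phenyl}butanoic acid | OC(=O)[C@@](CCO[Si](C)(C)C(C)(C)C)(c1ccccc1NC(=O)OC)C1=CC[C@@]2(CC1)N(C(=O)OC(C)(C)C)CC[C@@H]2O[Si](C)(C)C(C)(C)C | intermediate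
23 | methyl ester of 22 (key-step precursor; C7 R, C15 S, C20 R) | COC(=O)[C@@](CCO[Si](C)(C)C(C)(C)C)(c1ccccc1NC(=O)OC)C1=CC[C@@]2(CC1)N(C(=O)OC(C)(C)C)CC[C@@H]2O[Si](C)(C)C(C)(C)C | intermediate
24 | (2R,7S,15S,16R,20R)-dispiro[indoline-2,1'-cyclohexane-4',2''-pyrrolidine]: N1-CO2Me, C7-CO2Me, C7-CH2CH2OTBS, C16-CO2Me trans to N1, N4-Boc, C15-OTBS (key-step product) | COC(=O)[C@@H]1C[C@]2(N(C(=O)OC(C)(C)C)CC[C@@H]2O[Si](C)(C)C(C)(C)C)CC[C@@]14N(C(=O)OC)c1ccccc1[C@@]4(C(=O)OC)CCO[Si](C)(C)C(C)(C)C | intermediate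
25 | as 24 with CH2CH2Br on C7 (2R,7S,15S,16R,20R) | COC(=O)[C@@H]1C[C@]2(N(C(=O)OC(C)(C)C)CC[C@@H]2O[Si](C)(C)C(C)(C)C)CC[C@@]14N(C(=O)OC)c1ccccc1[C@@]4(C(=O)OC)CCBr | intermediate
26 | as 25 with free N4–H (hydrochloride) and free C15–OH | COC(=O)[C@@H]1C[C@]2(NCC[C@@H]2O)CC[C@@]14N(C(=O)OC)c1ccccc1[C@@]4(C(=O)OC)CCBr.Cl | intermediate
27 | CNP0144467.1, pentacyclic pyrroloazocine indoline triester with C15–OH (2R,7S,15S,16R,20R) | COC(=O)[C@@H]1C[C@@]23CC[C@@]14N(C(=O)OC)c1ccccc1[C@@]4(C(=O)OC)CCN2CC[C@@H]3O | target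

Total step count: 16. Longest linear sequence: 15 (steps 1–7 and 9–16; step 8 is the side branch).

Steps most likely to fail

Step 14 (key step). What may go wrong:
- the weakly nucleophilic carbamate attacks the hindered alkene too slowly;
- β-hydride elimination towards C17 outruns CO insertion;
- addition takes place on the N4 face.

The fallback splits the event into two known reactions that form the same bonds. It sets out from 23. Iodoamidation with NIS and NaHCO3 in MeCN at 0 °C in the dark should open the iodonium ion at the tertiary C2 by N1, anti and 5-exo, under the same half-chair control. This gives the trans-16-iodo indoline F1. The secondary iodide is then carbonylated by light-assisted, palladium-accelerated atom-transfer carbonylation: CO (40 atm), MeOH, K2CO3, Pd(PPh3)4 (5 mol %), xenon lamp. The C16 radical should take up CO on the face away from the axial N1 carbamate. The sequence comes back to the route at 24.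

Step 9. What may go wrong:
- reductive elimination at the congested C7 is slow;
- base cleaves the S–O bond of the triflate;
- catalyst control over the enolate face is insufficient.

The fallback forms an sp2–sp2 bond first and creates the quaternary centre by a 1,2-shift. It sets out from 12.
- Tryptophol is silylated (TBSCl, imidazole) to the silyl ether F2.
- F2 is borylated at the indole 2-position ([Ir(OMe)(cod)]2, dtbpy, B2pin2) to the 2-boronate F3.
- F3 is joined to 12 by Suzuki–Miyaura coupling (PdCl2(dppf), K3PO4, dioxane–H2O) to give the 2-alkenylindole F4.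
- NBS in THF–H2O–AcOH at 0 °C, with short contact, brominates the indole 3-position. Water adds to the imine carbon, and the alkenyl group migrates from the 2- to the 3-position (oxidative indole-to-oxindole rearrangement).

This gives 19 together with its C7 epimer F5. The two are diastereomers and are separated by chromatography. The sequence comes back at 19, and step 10 is no longer needed.

Step 7. What may go wrong:
- the two diastereotopic α-methylene groups are poorly discriminated if both chair forms of the ketone are populated;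
- the enolate equilibrates before triflation.

The fallback stores the regiochemical information in an enone. It sets out from 10. Mukaiyama dehydrogenation (LiN(i-Pr)2, THF, −78 °C, then N-tert-butylbenzenesulfinimidoyl chloride) gives the enone F6 and its C20 diastereomer F7, which are separated. F7 is returned to 10 by hydrogenation (H2, Pd/C). Conjugate reduction of F6 with LiBH(s-Bu)3 delivers hydride to C17 and gives enolate 11 regiospecifically. Trapping with N-(5-chloropyridin-2-yl)triflimide brings the sequence back at 12.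

Further compounds
F1 | step 14 | (2S,7S,15S,16R,20R)-16-iodo analogue of 24 (iodine in place of the C16 ester, trans to N1) | I[C@@H]1C[C@]2(N(C(=O)OC(C)(C)C)CC[C@@H]2O[Si](C)(C)C(C)(C)C)CC[C@@]14N(C(=O)OC)c1ccccc1[C@@]4(C(=O)OC)CCO[Si](C)(C)C(C)(C)C
F2 | step 9 | 3-{2-[(tert-butyldimethylsilyl)oxy]ethyl}-1H-indole | CC(C)(C)[Si](C)(C)OCCc1c[nH]c2ccccc12
F3 | step 9 | 3-{2-[(tert-butyldimethylsilyl)oxy]ethyl}-2-(4,4,5,5-tetramethyl-1,3,2-dioxaborolan-2-yl)-1H-indole | CC(C)(C)[Si](C)(C)OCCc1c(B2OC(C)(C)C(C)(C)O2)[nH]c2ccccc12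
F4 | step 9 | tert-butyl (4S,5R)-4-[(tert-butyldimethylsilyl)oxy]-8-(3-{2-[(tert-butyldimethylsilyl)oxy]ethyl}-1H-indol-2-yl)-1-azaspiro[4.5]dec-7-ene-1-carboxylate | CC(C)(C)[Si](C)(C)OCCc1c([nH]c2ccccc12)C1=CC[C@@]2(CC1)N(C(=O)OC(C)(C)C)CC[C@@H]2O[Si](C)(C)C(C)(C)C
F5 | step 9 | C7 epimer of 19 ((3S)-oxindole, 4S,5R) | O=C1Nc2ccccc2[C@]1(CCO[Si](C)(C)C(C)(C)C)C1=CC[C@@]2(CC1)N(C(=O)OC(C)(C)C)CC[C@@H]2O[Si](C)(C)C(C)(C)C
F6 | step 7 | tert-butyl (4S,5R)-4-[(tert-butyldimethylsilyl)oxy]-8-oxo-1-azaspiro[4.5]dec-6-ene-1-carboxylate | O=C1C=C[C@@]2(CC1)N(C(=O)OC(C)(C)C)CC[C@@H]2O[Si](C)(C)C(C)(C)C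
F7 | step 7 | tert-butyl (4S,5S)-4-[(tert-butyldimethylsilyl)oxy]-8-oxo-1-azaspiro[4.5]dec-6-ene-1-carboxylate | O=C1C=C[C@]2(CC1)N(C(=O)OC(C)(C)C)CC[C@@H]2O[Si](C)(C)C(C)(C)C
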